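Assumption: the alcohol dehydrogenase, catechol 1,2-dioxygenase and muconate cycloisomerase are used as catalysts (recombinant enzymes). Atom labels C1–C10 follow the macrolactone of the target (C1 = macrolactone C=O, C3/C4 = ring-fusion carbons, C6 = ketone, C9 = O-bearing methine); Cα = furyl-bearing lactone carbon.

**Retrosynthetic overview**
1. Cordycicadin B ⇐ ring expansion of the spiro seven-membered acyl ketal 17 (pseudo-ester → keto-macrolactone isomerisation, 7 → 10); the ten-membered ring is formed last.
2. 17 ⇐ kinetic protonation at Cα ⇐ spiro acyl ketal 15 ⇐ hydroxy keto acid 14 ⇐ ynone 13.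
3. 13 ⇐ opening of γ-lactone 10 by the acetylide of (R)-but-3-yn-2-ol, with translactonisation that creates the butyrolactone of the target.
4. 10 ⇐ anti-selective Michael addition of furylacetate 5 to (S)-muconolactone 8 (sets C4 from C3).
5. 5 ⇐ 2-furylacetonitrile + methyl vinyl ketone; 8 ⇐ catechol. Ring order: butenolide → γ-butyrolactone → spiro oxolane/seven-membered pseudo-ester → ten-membered lactone.

**Route**

Step 1
Reactants: 1 2-(furan-2-yl)acetonitrile
Product: 2 methyl 2-(furan-2-yl)acetate
Conditions: HCl (4 M in dioxane), MeOH, 0 °C → rt; then H2O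
Reagents that add atoms: methanol CO; water O
Why: Pinner reaction (HCl-mediated methanolysis of the nitrile, then hydrolysis) gives the methyl ester that serves as enolate precursor and later as internal acyl donor; no stereocentre is formed.

Step 2
Reactants: 2 methyl 2-(furan-2-yl)acetate; 3 but-3-en-2-one
Product: 4 methyl 2-[5-(3-oxobutyl)furan-2-yl]acetate
Conditions: 3 (1.5 equiv), BF3·OEt2 (10 mol %), MeNO2, −20 → 0 °C
Reagents that add atoms: none
Why: Lewis-acid-catalysed Friedel–Crafts conjugate addition of the furan to the enone occurs at the only free α-position (C5); no stereocentre.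

Step 3
Reactants: 4 methyl 2-[5-(3-oxobutyl)furan-2-yl]acetate
Product: 5 methyl 2-{5-[(3R)-3-hydroxybutyl]furan-2-yl}acetate
Conditions: Lactobacillus kefir alcohol dehydrogenase, NADP+ (cat.), i-PrOH (10 vol %), phosphate buffer pH 7.0, MgCl2, 30 °C
Reagents that add atoms: none
Why: Biocatalytic ketone reduction; this anti-Prelog dehydrogenase converts 4-arylbutan-2-ones into the (R)-alcohols with high ee, which sets the side-chain carbinol, and the ester survives at pH 7.

Step 4
Reactants: 6 catechol
Product: 8 (S)-muconolactone, via cis,cis-muconic acid 7 (not isolated)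
Conditions: catechol 1,2-dioxygenase, air (O2), Tris buffer pH 7.5, 30 °C; then muconate cycloisomerase, MnCl2 (cat.); acidify to pH 2, EtOAc extraction
Reagents that add atoms: dioxygen O=O
Why: Intradiol dioxygenase ring cleavage gives the cis,cis-diacid, and the cycloisomerase lactonises it (intramolecular oxa-Michael cycloisomerisation) under enzyme control to the (4S)-butenolide, which sets the future C3.

Step 5
Reactants: 5 methyl 2-{5-[(3R)-3-hydroxybutyl]furan-2-yl}acetate; 8 (S)-muconolactone
Product: 10 trans Michael adduct (2S,3S-lactone acid; both epimers at Cα), via dilithio enolate alkoxide 9 (not isolated)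
Conditions: 5, LiHMDS (2.1 equiv), THF, −78 °C; then 8 (pre-neutralised with 1.0 equiv LiHMDS, THF/DMPU), −78 °C, 2 h; AcOH, −78 °C
Reagents that add atoms: none
Why: Michael addition of the lithium ester enolate to the butenolide occurs anti to the γ-CH2CO2Li group, which fixes C4 relative to C3 (trans on this lactone); Cα forms unselectively and is set in step 8.

Step 6
Reactants: 10 trans Michael adduct; 11 (R)-but-3-yn-2-ol
Product: 13 ynone lactone acid (epimers at Cα), via seco hydroxy ynone methyl ester 12 (not isolated)
Conditions: 10, LiHMDS (3.0 equiv), THF, −78 °C; LiC≡CCH(OLi)CH3 [11 (1.5 equiv) + n-BuLi (3.0 equiv)], −78 °C, 1 h; AcOH, −78 °C; then PPTS (10 mol %), CH2Cl2, rt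
Reagents that add atoms: none
Why: Acetylide addition to the γ-lactone stops at the ynone stage (lactol alkoxide persists at −78 °C; ester masked as enolate, acid as carboxylate), and the freed C3–OH then translactonises onto the methyl ester (5-exo lactonisation), so the trans relationship of the old lactone becomes the cis C3/C4 fusion of the target butyrolactone; C9 (R) comes from 11.

Step 7
Reactants: 13 ynone lactone acid
Product: 15 spiro acyl ketal (epimers at Cα and at the spiro carbon), via hydroxy keto acid 14 (not isolated)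
Conditions: H2 (1 atm), 5 % Pd/C, EtOAc, rt; filter; PPTS (10 mol %), 4 Å MS, PhMe (0.02 M), 40 °C
Reagents that add atoms: none
Why: Catalytic hydrogenation saturates the ynone, then acid-catalysed dehydrative pseudo-ester formation (C9–OH and the carboxylic acid both add to the C6 oxocarbenium, as in spiroketal and THP-ester chemistry) masks ketone, alcohol and acid in one seven-membered acyl ketal; the spiro centre is uncontrolled and is lost in step 9.

Step 8
Reactants: 15 spiro acyl ketal
Product: 17 all-cis spiro acyl ketal (αS), via dilithio lactone enolate 16 (not isolated)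
Conditions: LiHMDS (2.1 equiv), THF, −78 °C, 30 min; AcOH in THF, −78 °C
Reagents that add atoms: none
Why: Kinetic protonation of the α-furyl lactone enolate (the only C–H near pKa 20 now that the ketone is a ketal) from the convex face, opposite the cis-fused seven-membered ring, places the furan cis to C5 and sets Cα (S).

Step 9
Reactants: 17 all-cis spiro acyl ketal
Product: 18 Cordycicadin B
Conditions: (PhO)2P(O)OH (10 mol %), PhMe (5 mM), 80 °C
Reagents that add atoms: none
Why: Proposed new method: ring-expanding pseudo-ester → normal-ester isomerisation, in which protonation of the oxolane oxygen opens the spiro ketal to an O-acylated oxocarbenium ion whose own released C9–OH attacks the acyl carbon through a seven-membered transition state, so the seven-membered lactone grows to the ten-membered keto lactone with C9 untouched; it is driven by ketone + ester being more stable than an acyl ketal and is intramolecular by design because the nucleophile is unmasked only in the activated molecule, and the closest known reaction types are acid-catalysed acyl transfer from isopropenyl esters through 2-alkoxy-2-acyloxy ketals, the pseudo-ester/normal-ester isomerisation of keto acids and ring enlargement by side-chain incorporation.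

**Compound list**
1 | 2-(furan-2-yl)acetonitrile | N#CCc1ccco1 | starting material
2 | methyl 2-(furan-2-yl)acetate | COC(=O)Cc1ccco1 | intermediate
3 | but-3-en-2-one | CC(=O)C=C | starting material
4 | methyl 2-[5-(3-oxobutyl)furan-2-yl]acetate | COC(=O)Cc1ccc(CCC(C)=O)o1 | intermediate
5 | methyl 2-{5-[(3R)-3-hydroxybutyl]furan-2-yl}acetate | COC(=O)Cc1ccc(CC[C@@H](C)O)o1 | intermediate
6 | catechol | Oc1ccccc1O | starting material
7 | (2Z,4Z)-hexa-2,4-dienedioic acid (cis,cis-muconic acid) | OC(=O)/C=C\C=C/C(=O)O | intermediate
8 | (S)-muconolactone, 2-[(2S)-5-oxo-2,5-dihydrofuran-2-yl]acetic acid | OC(=O)C[C@H]1C=CC(=O)O1 | intermediate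
9 | dilithio enolate alkoxide of 5 | COC(O[Li])=Cc1ccc(CC[C@@H](C)O[Li])o1 | intermediate
10 | 2-[(2S,3S)-3-{1-[5-((3R)-3-hydroxybutyl)furan-2-yl]-2-methoxy-2-oxoethyl}-5-oxooxolan-2-yl]acetic acid (2,3-trans; epimers at Cα) | O=C1C[C@@H](C(C(=O)OC)c2ccc(CC[C@@H](C)O)o2)[C@H](CC(=O)O)O1 | intermediate
11 | (R)-but-3-yn-2-ol | C#C[C@@H](C)O | starting material
12 | (3S,4S,9R)-3,9-dihydroxy-4-{1-[5-((3R)-3-hydroxybutyl)furan-2-yl]-2-methoxy-2-oxoethyl}-6-oxodec-7-ynoic acid (seco hydroxy ynone methyl ester) | COC(=O)C(c1ccc(CC[C@@H](C)O)o1)[C@H](CC(=O)C#C[C@@H](C)O)[C@@H](O)CC(=O)O | intermediate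
13 | 2-[(2S,3S)-4-{5-[(3R)-3-hydroxybutyl]furan-2-yl}-3-[(5R)-5-hydroxy-2-oxohex-3-yn-1-yl]-5-oxooxolan-2-yl]acetic acid (epimers at Cα) | O=C1O[C@@H](CC(=O)O)[C@@H](CC(=O)C#C[C@@H](C)O)C1c1ccc(CC[C@@H](C)O)o1 | intermediate
14 | 2-[(2S,3S)-4-{5-[(3R)-3-hydroxybutyl]furan-2-yl}-3-[(5R)-5-hydroxy-2-oxohexyl]-5-oxooxolan-2-yl]acetic acid (open form of the lactol; epimers at Cα) | O=C1O[C@@H](CC(=O)O)[C@@H](CC(=O)CC[C@@H](C)O)C1c1ccc(CC[C@@H](C)O)o1 | intermediate
15 | spiro acyl ketal: C1 carboxyl oxygen and O9 both on C6 (oxepan-2-one spiro-fused to a (5R)-5-methyloxolane and cis-fused at C3/C4 to the α-furyl butyrolactone; epimers at Cα and spiro carbon) | O=C1O[C@H]2CC(=O)OC3(CC[C@@H](C)O3)C[C@H]2C1c1ccc(CC[C@@H](C)O)o1 | intermediate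
16 | dilithio lactone enolate alkoxide of 15 | [Li]OC=1O[C@H]2CC(=O)OC3(CC[C@@H](C)O3)C[C@H]2C=1c1ccc(CC[C@@H](C)O[Li])o1 | intermediate
17 | all-cis spiro acyl ketal (C3 S, C4 S, Cα S; furan cis to C5 and C2) | O=C1O[C@H]2CC(=O)OC3(CC[C@@H](C)O3)C[C@H]2[C@H]1c1ccc(CC[C@@H](C)O)o1 | intermediate
18 | Cordycicadin B | C[C@@H]1CCC(=O)C[C@@H]2[C@H](CC(=O)O1)OC(=O)[C@@H]2c1ccc(CC[C@@H](C)O)o1 | target

**Step count and risks**
Total steps: 9. Longest linear sequence: 8 (steps 1, 2, 3, 5, 6, 7, 8, 9).

Three steps most likely to fail:

Step 5 (Michael addition with unprotected acid and alcohol). The ester enolate may deprotonate the γ-position of 8, which would racemise C3, and the lithium carboxylate may be poorly soluble. Fallback, setting out from 5 and 8 and returning at 10: a Lewis-acid Mukaiyama–Michael reaction in place of the polyanionic enolate. Ester 5 is converted with LiHMDS/TMSCl into the bis-silylated ketene acetal F1, and 8 with TMSCl/Et3N into trimethylsilyl muconolactonate F2. TMSOTf (cat.) in CH2Cl2 at −78 °C joins them anti to the γ-substituent, and dilute aqueous acid removes all silyl groups to give 10.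

Step 6 (acetylide addition to a trilithiated substrate). Double addition is possible, as is cyclisation of the ester enolate onto the ynone if the lactol alkoxide collapses early. Fallback, setting out from 10 and returning at 14: an sp3 organolithium instead of the acetylide, so no ynone and no hydrogenation. Commercial (R)-butane-1,3-diol is iodinated selectively at the primary position (I2, PPh3, imidazole) to (R)-4-iodobutan-2-ol F3. n-BuLi then t-BuLi (−78 °C) give the dilithio reagent (3R)-3-(lithiooxy)butyllithium F4, which adds once to the lactone of trilithiated 10. Acetic acid quench gives the saturated seco hydroxy keto methyl ester F5, and PPTS lactonises it to 14, which continues with the acid/sieves part of step 7.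

Step 9 (the new ring expansion). The acyl ketal may only equilibrate with enol ether and acid, the furan β-carbon may attack the C6 cation, or Cα may epimerise on heating. Fallback with known chemistry, setting out from 17 and returning at 18: the side-chain alcohol is silylated (TBSOTf, 2,6-lutidine) to the TBS ether of the spiro acyl ketal F6. Mild hydrolysis of the acyl ketal (AcOH/THF/H2O, rt) gives the all-cis hydroxy keto acid TBS ether F7. Shiina macrolactonisation (MNBA, DMAP, CH2Cl2, high dilution) closes the ten-membered ring to O-TBS Cordycicadin B F8, and HF·pyridine gives 18.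

Further compounds
F1 | step 5 | methyl ketene acetal of 5 as O-trimethylsilyl ketene acetal and trimethylsilyl ether | COC(O[Si](C)(C)C)=Cc1ccc(CC[C@@H](C)O[Si](C)(C)C)o1
F2 | step 5 | trimethylsilyl (S)-muconolactonate | C[Si](C)(C)OC(=O)C[C@H]1C=CC(=O)O1
F3 | step 6 | (R)-4-iodobutan-2-ol | ICC[C@@H](C)O
F4 | step 6 | (3R)-3-(lithiooxy)butyllithium | [Li]CC[C@@H](C)O[Li]
F5 | step 6 | (3S,4S,9R)-3,9-dihydroxy-4-{1-[5-((3R)-3-hydroxybutyl)furan-2-yl]-2-methoxy-2-oxoethyl}-6-oxodecanoic acid | COC(=O)C(c1ccc(CC[C@@H](C)O)o1)[C@H](CC(=O)CC[C@@H](C)O)[C@@H](O)CC(=O)O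
F6 | step 9 | TBS ether of the all-cis spiro acyl ketal 17 | O=C1O[C@H]2CC(=O)OC3(CC[C@@H](C)O3)C[C@H]2[C@H]1c1ccc(CC[C@@H](C)O[Si](C)(C)C(C)(C)C)o1
F7 | step 9 | all-cis hydroxy keto acid with side-chain TBS ether | O=C1O[C@@H](CC(=O)O)[C@@H](CC(=O)CC[C@@H](C)O)[C@H]1c1ccc(CC[C@@H](C)O[Si](C)(C)C(C)(C)C)o1
F8 | step 9 | O-TBS Cordycicadin B | C[C@@H]1CCC(=O)C[C@@H]2[C@H](CC(=O)O1)OC(=O)[C@@H]2c1ccc(CC[C@@H](C)O[Si](C)(C)C(C)(C)C)o1
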